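(The readings stem from a simulated flask with made-up constants; noise was put on by code.)

The vessel is closed, stirred and held at one temperature, and it starts with equal charges of starting material and second substrate and a trace of free catalyst.

all flasks: starting material 0.20 M

|  | second substrate | free catalyst | temperature | remark | time |
|---|---|---|---|---|---|
| beta | 0.20 M | 0.13 mM | 10 °C | run made earlier |  |
| alpha | 0.20 M | 0.30 mM | 29 °C | run made earlier |  |
| birch | 0.200 M | 0.20 mM | 25 °C |  | 2.0 h |
| elm | 0.200 M | 0.20 mM | 33 °C |  | 2.0 h |

- beta (time / h: target / %, starting material / %, catalyst intermediate A / %): 0.200: 0.7, 99.7, 0.4; 0.667: 0.9, 97.2, 0.3; 1.00: 0.6, 95.6, 0.3; 2.00: 1.2, 90.4, 0; 3.00: 3.0, 85.7, 1.2; 4.00: 2.8, 81.9, 0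
- alpha (time / min: target / %, starting material / %, catalyst intermediate A / %): 6.00: 1.2, 94.4, 0.1; 20.0: 4.8, 83.9, 0.7; 30.0: 6.0, 76.7, 0; 50.0: 11.9, 62.5, 0; 80.0: 32.1, 35.2, 0; 90.0: 41.7, 26.6, 0; 120: 59.1, 9.8, 0

(each reading ± 0.5 percentage points)

- the analysis behind the earlier runs scatters by 0.5 percentage points, standard deviation
- a reading or a percentage of target counts all its forms, free or not
- a reading of starting material is of its free form alone

1. which of these there is most of at the end, counted by the starting material in it, birch (catalyst intermediate A / target / starting material)
2. which of these there is most of at the end, counted by the starting material in it, elm (catalyst intermediate A / target / starting material)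
3. how much there is at the end of the one of these that leads, in percent of the starting material charged: birch
4. how much there is at the end of the one of these that leads, in percent of the starting material charged: elm

I work in fractions of the charge. Alpha's starting material falls almost straight up to 90.0 min, so I replace that curve by its mean fall, 0.489 h⁻¹. Scaled to the catalyst of birch and elm, alpha gives 0.326 h⁻¹ and beta gives 0.0696 h⁻¹. I let each degree multiply the fall by the same factor, which gives 0.236 h⁻¹ for birch and 0.452 h⁻¹ for elm.

Mean fall times hours is the dose: 0.471 for birch, 0.903 for elm.

Two extreme flasks can be done in the head. In a zero-order flask the fraction left is one minus the dose. In a first-order flask it is the exponential of minus the dose. That brackets birch at 52.9% to 62.4% and elm at 9.70% to 40.5%.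

Alpha tests the bracket. Its dose at 120 min is 0.979, and its reading of 9.8% lies above the line and below the exponential. At 50.0 min the line misses by 3.3 percentage points. So I stay near the line and commit to about 52.9% starting material for birch.

Alpha reaches elm's dose at 111 min, and from its reading at 90.0 min on it shows more target than starting material. I take equal dose as equal state. Reading between alpha's values on either side of that time gives elm about 53.7% target, more than the top of elm's bracket for starting material, so I commit to target for elm.

The forecast differs a little: starting material at 55% for birch, target at 50% for elm. Its ground: “SM falls almost linearly in both runs”.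

The flasks give starting material at 52.6% for birch and target at 48.9% for elm, so the forecast stands within its margins.

    starting material + free catalyst ⇌ catalyst intermediate A (K = 13.4 M⁻¹, k = 2.29 M⁻¹ s⁻¹, Ea = 37.0 kJ mol⁻¹, ΔH = −37.0 kJ mol⁻¹)
    catalyst intermediate A → free catalyst + target (k = 0.502 s⁻¹, Ea = 82.0 kJ mol⁻¹)
    second substrate + free catalyst ⇌ catalyst intermediate B (K = 363 M⁻¹, k = 19.6 M⁻¹ s⁻¹, Ea = 46.0 kJ mol⁻¹, ΔH = −24.0 kJ mol⁻¹)
    catalyst intermediate B → free catalyst + second product (k = 0.128 s⁻¹, Ea = 68.0 kJ mol⁻¹)
    crystals ⇌ target, rate k5*(cs5 - [target]) while solid is left; crystals form when [target] > cs5 (solubility = 50.0 mM, k = 0.00184 s⁻¹)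
    starting material ⇌ dormant form (K = 1.86, k = 7.19 × 10⁻⁵ s⁻¹, Ea = 87.0 kJ mol⁻¹, ΔH = −33.0 kJ mol⁻¹)
    (constants at 25 °C)

Birch ends 0.23 points under its line of 52.9%, and a single reading in the earlier runs scatters by 0.5 points. Its charge stands as 52.6% starting material, 14.2% target and 33.2% dormant form, so the fall of starting material is not the rise of target. A flask like birch at 50 °C takes the same reckoning, with dose 3.60. Its line gives 0% and its exponential 2.73%. That flask holds 1.38% starting material and 97.2% target.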